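## Conventions and assumptions

- The terpene carbons keep the decalin locants of the target in every bicyclic intermediate: C3 (bears the aryloxy group and a methyl group in the target), C4, C4a (ring-fusion CH), C5, C6 (bears the 2-hydroxypropan-2-yl group), C7, C8, C8a (ring-fusion carbon with the angular methyl), C1, C2. Ring A is C1–C4/C4a/C8a; ring B is C4a/C5–C8/C8a. β is the face of the C8a methyl group, α the opposite face.
- Assumption on step 4: the (R)-BINAP ligand is assigned by analogy with acyclic α,β-unsaturated acids of the same substitution pattern. If the cyclic acid responds with the opposite sense, the (S)-ligand is used and nothing else changes.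
- Compounds 1, 2, 11, 13, 20, 21 and 25 are taken as catalogue chemicals.

## Analysis of the target

The target is a mono-ether of a 3',5-diallylbiphenyl-2,4'-diol. The oxygen ortho to the biaryl bond is attached to C3 of a trans-fused decalin (rings A and B). The decalin has four stereocentres: C3 (aryloxy axial on the α face, methyl equatorial on the β face), C4a (H on the α face), C6 (2-hydroxypropan-2-yl, equatorial, β) and C8a (angular methyl, axial, β). The ring fusion is trans; the C8a methyl is cis to the C6 side chain and to the C3 methyl, and trans to the aryloxy group. C3, C6 and C8a are not adjacent to one another, so each relationship has to be relayed through the ring system. The sensitive groups are the tertiary alkyl aryl ether (ionises in acid), the tertiary alcohol (dehydration), two allyl groups (migration into conjugation, no hydrogenation late in the route) and a free phenol. Three things make the synthesis hard: the bond between a hindered axial tertiary oxygen and an ortho-substituted arene, the quaternary C8a in a defined relation to the remote C6, and two tertiary hydroxyls that must be told apart. The strategy rests on the fact that rings A and B, with oxygen at C3 and a carbon substituent at C6, are the skeleton of a 7-methoxytetralin substituted at its C2. Ring A is the anisole ring and only the C8a methyl is missing. Birch reduction leaves a tetrasubstituted C4a=C8a alkene exactly where that carbon must be attached.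

## Retrosynthetic reasoning

**31 to 30.** The last operation is removal of a triethylsilyl group from the side-chain oxygen. The group is there because the side-chain hydroxyl and the C3 hydroxyl are both tertiary, and only the C3 oxygen may be arylated.

**30 to 29.** The allyl–aryl bond para to the ether oxygen is cut, leaving an aryl chloride. A chloride survives all earlier steps and does not compete with bromide in the preceding coupling. The forward step must couple an allyl–metal reagent without moving either double bond.

**29 to 24 and 28.** The biaryl bond is cut. This is the convergent cut: boronate 28 already carries its allyl group and the free phenol, so no protecting group is needed on that ring. The forward coupling must react at C–Br and leave C–Cl. Boronate 28 goes back through bromophenol 27 to allyl ether 25 by an aromatic Claisen rearrangement, which places the allyl group ortho to oxygen.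

**24 to 19 and 23.** The aryl–oxygen bond is cut, not the C3–oxygen bond. Cutting C3–O would need a stereocontrolled substitution at a tertiary carbon. Cutting aryl–O leaves the C3 configuration to an earlier, reliable carbonyl addition. The forward step is arylation of the tertiary alkoxide of 19 by iodonium salt 23, which comes from aryl iodide 20 and arene 21.

**19 to 18 to 17 to 16.** The C3–methyl bond is cut to decalone 18; a bulky methyl nucleophile must enter equatorially. The C4a–H bond is traced to enone 17 by dissolving-metal reduction, which gives the trans fusion. Silyl ether 17 comes from hydroxy enone 16.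

**16 to 14.** The C8a methyl group is traced back to the CH2 of a cyclopropane fused across C4a–C8a. Hydrolysis of the ketal and homoconjugate opening of the cyclopropyl ketone deliver the methyl and the C4=C4a enone together. This converts the problem of a quaternary methyl into face-selective addition to an alkene.

**14 to 12 and 13 (key disconnection).** The C4a–CH2 and C8a–CH2 bonds are cut. The cut is made here because the C4a=C8a alkene is the one that dearomatisation leaves behind, and because the C6 carbinol is available to steer a zinc carbenoid. The forward step must put the CH2 on the β face.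

**12 to 10 to 9.** The ketal is formed from the enol ether of the Birch product 10, which comes from methoxytetralin carbinol 9. The dearomatisation supplies ring A with its C3 oxygen and the ring-fusion alkene in one step.

**9 to 8 to 7 to 6.** The carbinol comes from ester 8 by double methyl addition. The C6 stereocentre of acid 7 is set by asymmetric hydrogenation of unsaturated acid 6, the only step in which absolute configuration is introduced.

**6 to 5 to 3 to 1 and 2.** Carboxylation of tetralone 1 with carbonate 2 places the future side-chain carbon at C6. Reduction and dehydration remove the carbonyl oxygen and leave the alkene needed for the hydrogenation.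

## Alternatives that were turned down

**Alternative 1:** The C3–C4 bond of ring A is cut, with the aryl–O–C3 bond already in place. Aryl ester A1 would be methylenated at its carbonyl group by a titanium methylidene reagent to aryl enol ether A2. Acid would protonate A2 at its terminal carbon; the aryloxy-stabilised cation at C3 would be captured by the exocyclic methylene carbon on ring B (the future C4), and proton loss would give octalin A3 with a C4a=C5 alkene.
- For: the aryl–oxygen bond comes from simple acylation of a phenol, so arylation of a hindered tertiary alkoxide is avoided. On this point the alternative is stronger than the chosen route.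
- Against: the C3 configuration is decided in a cation–alkene closure in which methyl and aryloxy compete for the axial position without an evident bias. A3 is a tertiary alkyl aryl ether that can ionise under the acid that forms it, and the silyl ether is acid-labile too. The proton can be lost towards C4 as well as C5. The C4a=C5 alkene must then be saturated from the α face in the presence of aryl bromide and chloride. Ring B with its quaternary C8a and the C6 substituent must first be made enantiopure, which costs about as much as the whole decalin in the chosen route.
- Comparison: the chosen route sets C3 by carbonyl addition to a rigid trans-decalone and takes both rings from a flat tetralone. It pays for this with the O-arylation step.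

**Alternative 2:** The C8a–C1 and C4–C4a bonds of ring A are cut (Robinson annulation) and ring B is taken from the chiral pool. (5R)-Dihydrocarvone A4 would be condensed with an enantiopure benzylic amine to imine A5. Its more substituted secondary enamine tautomer adds to but-3-en-2-one A6 at the methyl-bearing carbon (the future C8a); hydrolysis and base-mediated aldol condensation give octalenone A7. Markovnikov hydration of the isopropenyl group of A7 would give the same hydroxy enone as compound 16.
- For: it reaches the level of 16 in three or four steps where the chosen route needs ten. The quaternary centre is controlled by an auxiliary with strong precedent on 2-methylcyclohexanones, and the C6 centre is bought. On step economy and on the security of C8a this alternative is stronger.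
- Against: two controlling elements act at once (the resident substituent and the amine), and the required cis relation between the C8a methyl and the C6 group is the one the resident substituent alone disfavours, so the result depends on a matched pairing. Enantiopurity is limited by the terpene feedstock. The isopropenyl group must be hydrated in the presence of an enone, which radical hydration conditions also attack.
- Comparison: the chosen route offers a catalytic source of chirality with both antipodes equally accessible, has the tertiary hydroxyl in place from the start and uses it as the directing group. It is longer, and that is the price.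

**Alternative 3:** The C5–C6 bond of ring B is cut together with the C–O bond of the tertiary alcohol. Silyl dienol ether A8, a cyclohexenone-derived diene carrying at C8a the methyl group and a 4-methylpent-3-enyl chain, would be oxidised at an anode. The exocyclic terminus of the radical cation (C5) adds to the trisubstituted alkene at C6; the tertiary radical is oxidised again and the cation is captured by the aqueous co-solvent, giving hydroxy enone A9, identical with compound 16.
- For: ring B, the C6 stereocentre and the tertiary alcohol are formed in one operation, and the enone appears without an acid step. In bond construction per step it is stronger than the chosen route.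
- Against: the quaternary C8a must already exist enantiopure in A8, so the main stereochemical problem moves to the preparation of A8. C6 is then set relative to C8a in a radical-cation closure whose chair-like preference is plausible but not enforced. The cation can lose a proton instead of being hydroxylated, and electrolysis equipment is required.
- Comparison: the chosen route sets C6 first by a robust catalytic hydrogenation and derives C8a from it, one stereocentre at a time, from a cheap tetralone.

Key step: step 9

## Route

Step 1
Reactants: 1 7-methoxy-1-tetralone; 2 dimethyl carbonate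
Product: 3 methyl 7-methoxy-1-oxo-1,2,3,4-tetrahydronaphthalene-2-carboxylate (racemic, keto/enol mixture)
Conditions: NaH, (MeO)2CO, THF, reflux; aq. HCl
Reagents that add atoms: dimethyl carbonate (2), COC(=O)OC
Why: Crossed Claisen condensation of the ketone enolate with a carbonate; the only enolisable position of the aryl ketone is acylated, and deprotonation of the β-keto ester drives the equilibrium.

Step 2
Reactants: 3 methyl 7-methoxy-1-oxo-1,2,3,4-tetrahydronaphthalene-2-carboxylate
Product: 5 methyl 7-methoxy-3,4-dihydronaphthalene-2-carboxylate, via hydroxy ester 4 (not isolated)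
Conditions: NaBH4, MeOH, 0 °C; solvent exchange; TsOH·H2O (cat.), PhMe, reflux, Dean–Stark
Reagents that add atoms: none
Why: NaBH4 reduces the aryl ketone and leaves the ester; the benzylic β-hydroxy ester then dehydrates under acid catalysis to the alkene conjugated with both the arene and the ester.

Step 3
Reactants: 5 methyl 7-methoxy-3,4-dihydronaphthalene-2-carboxylate
Product: 6 7-methoxy-3,4-dihydronaphthalene-2-carboxylic acid
Conditions: LiOH·H2O, THF/MeOH/H2O, 50 °C; aq. HCl
Reagents that add atoms: lithium hydroxide, [Li+].[OH-]
Why: Saponification of a methyl ester; the free acid is needed because carboxylate binding to ruthenium organises the next step.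

Step 4
Reactants: 6 7-methoxy-3,4-dihydronaphthalene-2-carboxylic acid
Product: 7 (2R)-7-methoxy-1,2,3,4-tetrahydronaphthalene-2-carboxylic acid
Conditions: H2 (pressure), Ru(OAc)2[(R)-BINAP] (cat.), MeOH, rt
Reagents that add atoms: none
Why: Carboxylate-directed asymmetric hydrogenation of a trisubstituted α,β-unsaturated acid with a Ru–BINAP dicarboxylate catalyst; hydrogen is delivered to one enantioface of the chelated alkene and sets the stereocentre that becomes C6; enantiomeric purity can be raised by crystallising an ammonium salt of 7.

Step 5
Reactants: 7 (2R)-7-methoxy-1,2,3,4-tetrahydronaphthalene-2-carboxylic acid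
Product: 8 methyl (2R)-7-methoxy-1,2,3,4-tetrahydronaphthalene-2-carboxylate
Conditions: MeOH, H2SO4 (cat.), reflux
Reagents that add atoms: methanol, CO
Why: Fischer esterification; the stereocentre next to the carbonyl is not enolised under these acidic conditions.

Step 6
Reactants: 8 methyl (2R)-7-methoxy-1,2,3,4-tetrahydronaphthalene-2-carboxylate
Product: 9 2-[(2R)-7-methoxy-1,2,3,4-tetrahydronaphthalen-2-yl]propan-2-ol
Conditions: CH3MgBr (3 equiv), THF, 0 °C → rt; aq. NH4Cl
Reagents that add atoms: methylmagnesium bromide, C[Mg]Br
Why: Double Grignard addition to an ester gives the dimethyl carbinol; the intermediate methyl ketone is consumed faster than it is enolised, so the stereocentre is kept.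

Step 7
Reactants: 9 2-[(2R)-7-methoxy-1,2,3,4-tetrahydronaphthalen-2-yl]propan-2-ol
Product: 10 2-[(2R)-7-methoxy-1,2,3,4,5,8-hexahydronaphthalen-2-yl]propan-2-ol (enol ether C2=C3 and tetrasubstituted C4a=C8a alkene in target locants)
Conditions: Li, NH3(l), THF, t-BuOH, −78 → −33 °C; MeOH, then NH4Cl
Reagents that add atoms: none
Why: Birch reduction of an anisole; protonation ortho and meta to the methoxy group leaves the enol ether double bond and places the second double bond between the two alkyl-bearing carbons, that is at C4a=C8a; the tertiary alkoxide is inert.

Step 8
Reactants: 10 2-[(2R)-7-methoxy-1,2,3,4,5,8-hexahydronaphthalen-2-yl]propan-2-ol; 11 ethylene glycol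
Product: 12 C3 ethylene ketal of (6R)-6-(2-hydroxypropan-2-yl)-1,2,4,5,6,7,8-heptahydronaphthalen-3-one with the C4a=C8a alkene (target locants)
Conditions: HOCH2CH2OH, TsOH·H2O (cat.), CH2Cl2, 4 Å sieves, rt; Et3N
Reagents that add atoms: ethylene glycol (11), OCCO
Why: Acid-catalysed ketalisation of an enol ether (protonation at C2, capture of the oxocarbenium ion by the diol, loss of methanol); the conditions are mild enough to keep the tetrasubstituted alkene out of conjugation and to spare the tertiary alcohol.

Step 9
Reactants: 12 C3 ethylene ketal with the C4a=C8a alkene; 13 diiodomethane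
Product: 14 (6R)-3,3-ethylenedioxy-4a,8a-methanodecalin with the methano bridge on the β face, cis to the C6 2-hydroxypropan-2-yl group
Conditions: Et2Zn (2 equiv), CH2Cl2, 0 °C; then CH2I2 (2 equiv), 0 °C → rt; aq. NH4Cl
Reagents that add atoms: diiodomethane (13), ICI
Why: Et2Zn first converts the C6 carbinol into its ethylzinc alkoxide and, with CH2I2, gives an iodomethylzinc carbenoid held at that oxygen; the carbenoid carbon is transferred to the C4a=C8a bond through the concerted butterfly-type transition state of the Simmons–Smith reaction, forming C4a–CH2 and C8a–CH2 in one syn addition. The closest known reaction type is the hydroxyl-directed Et2Zn/CH2I2 cyclopropanation of cyclic alkenols, including tetrasubstituted ring-fusion alkenes of Birch-derived octalins. The three-membered ring is closed by a [2+1] addition across an existing ring bond, so it is necessarily cis-fused to both six-membered rings. The new stereocentres C4a and C8a are set together and relative to C6: the side chain is equatorial on the half-chair of ring B, its favoured rotamer places oxygen anti to the axial C6–H and therefore on the β side, and zinc bound there can reach only the β face of the alkene. The step needs face selectivity and nothing else, since there is one alkene and the dioxolane is inert; the ketal oxygens lie on both faces and give no bias of their own. To let the alkoxide-bound pathway dominate, the alkoxide is formed before CH2I2 is added, the solvent is non-coordinating and the excess of carbenoid is kept small. The β-methano bridge later becomes the β-methyl at C8a, cis to the C6 side chain as in the target.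

Step 10
Reactants: 14 (6R)-3,3-ethylenedioxy-4a,8a-methanodecalin carbinol
Product: 16 (4aS,7R)-7-(2-hydroxypropan-2-yl)-4a-methyl-4,4a,5,6,7,8-hexahydronaphthalen-2(3H)-one (systematic numbering; C8a-methyl C4=C4a enone in target locants), via cyclopropyl ketone 15 (not isolated)
Conditions: 2 M aq. H2SO4/THF, 60 °C
Reagents that add atoms: water, O
Why: Ketal hydrolysis gives cyclopropyl ketone 15, whose enol towards C4 is a donor-substituted vinylcyclopropane; protonation at the cyclopropane CH2 with cleavage of the C4a–CH2 bond (homoconjugate acid cleavage of a β,γ-cyclopropyl ketone) leaves that carbon as the C8a methyl and gives the C4=C4a enone; no ring bond at C8a is broken, so its configuration is kept, and the aqueous acid with a non-nucleophilic counter-ion lets water recapture the tertiary carbinol if it ionises.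

Step 11
Reactants: 16 C8a-methyl hydroxy enone
Product: 17 triethylsilyl ether of 16 at the side-chain oxygen
Conditions: Et3SiOTf, 2,6-lutidine, CH2Cl2, −78 °C
Reagents that add atoms: triethylsilyl trifluoromethanesulfonate, CC[Si](CC)(CC)OS(=O)(=O)C(F)(F)F
Why: Silyl triflate/hindered pyridine silylation of a tertiary alcohol, faster at low temperature than soft enolisation of the enone (any silyl dienol ether is hydrolysed on work-up); the ether masks this hydroxyl so that only the C3 hydroxyl made in step 13 can be arylated.

Step 12
Reactants: 17 silyl ether enone
Product: 18 trans-fused (6R)-8a-methyl-6-[2-(triethylsilyloxy)propan-2-yl]decalin-3-one (C4a–H α, C8a–CH3 β)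
Conditions: Li, NH3(l), THF, t-BuOH (1 equiv), −78 °C; solid NH4Cl
Reagents that add atoms: none
Why: Dissolving-metal conjugate reduction of the enone; the β-carbon C4a is protonated axially, anti to the C8a methyl group (stereoelectronic control), which gives the trans ring fusion, and the lithium enolate is protonated on work-up.

Step 13
Reactants: 18 trans-decalone
Product: 19 tertiary alcohol with axial α-hydroxyl and equatorial β-methyl at C3 (side-chain oxygen silylated)
Conditions: CH3Ti(OiPr)3, Et2O, −20 °C → rt; aq. NH4Cl
Reagents that add atoms: methyltitanium triisopropoxide, C[Ti](OC(C)C)(OC(C)C)OC(C)C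
Why: Carbonyl addition of a bulky, weakly basic methyltitanium reagent to a conformationally fixed cyclohexanone; equatorial attack avoids the axial hydrogens at C1 and C4a on the α face, so the methyl group becomes equatorial (β) and the new hydroxyl axial (α), as the target requires.

Step 14
Reactants: 20 2-bromo-4-chloro-1-iodobenzene; 21 1,3,5-trimethoxybenzene
Product: 23 (2-bromo-4-chlorophenyl)(2,4,6-trimethoxyphenyl)iodonium 4-methylbenzenesulfonate, via hydroxy(tosyloxy)iodoarene 22 (not isolated)
Conditions: mCPBA, TsOH·H2O, MeCN, 75 °C; then 21, rt
Reagents that add atoms: 1,3,5-trimethoxybenzene (21), COc1cc(OC)cc(OC)c1; p-toluenesulfonic acid monohydrate, Cc1ccc(S(=O)(=O)O)cc1.O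
Why: One-pot oxidation of the aryl iodide to the trivalent iodine species 22 followed by electrophilic substitution of the electron-rich arene at iodine; this is the standard preparation of aryl(trimethoxyphenyl)iodonium tosylates.

Step 15
Reactants: 19 tertiary alcohol; 23 iodonium tosylate
Product: 24 2-bromo-4-chlorophenyl ether of 19 at the C3 oxygen
Conditions: NaH, THF, 50 °C; then 23, rt
Reagents that add atoms: iodonium tosylate (23), COc1cc(OC)c([I+]c2ccc(Cl)cc2Br)c(OC)c1.Cc1ccc(S(=O)(=O)[O-])cc1
Why: Metal-free O-arylation of an alkoxide with a diaryliodonium salt, a reaction documented for tertiary alkoxides; the alkoxide replaces tosylate at iodine and ligand coupling transfers the electron-poorer, ortho-substituted 2-bromo-4-chlorophenyl group while the trimethoxyphenyl group leaves as the aryl iodide; the C3–O bond is not broken, so the C3 configuration is kept.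

Step 16
Reactants: 25 allyl 4-bromophenyl ether
Product: 27 2-allyl-4-bromophenol, via ortho-dienone 26 (not isolated)
Conditions: PhNEt2, 200 °C
Reagents that add atoms: none
Why: Aromatic Claisen rearrangement ([3,3]-sigmatropic shift, then tautomerisation); the two ortho positions are equivalent and the para position is blocked by bromine.

Step 17
Reactants: 27 2-allyl-4-bromophenol
Product: 28 2-allyl-4-(4,4,5,5-tetramethyl-1,3,2-dioxaborolan-2-yl)phenol
Conditions: B2pin2, Pd(dppf)Cl2 (cat.), KOAc, 1,4-dioxane, 90 °C
Reagents that add atoms: bis(pinacolato)diboron, CC1(C)OB(OC1(C)C)B1OC(C)(C)C(C)(C)O1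
Why: Miyaura borylation of an aryl bromide; the weakly basic acetate conditions tolerate the free phenol and the terminal alkene.

Step 18
Reactants: 24 2-bromo-4-chlorophenyl ether; 28 arylboronate
Product: 29 5-chloro-2-(terpenyloxy)biaryl carrying the 3-allyl-4-hydroxyphenyl ring (side-chain oxygen silylated)
Conditions: Pd(dppf)Cl2 (cat.), K3PO4, 1,4-dioxane/H2O, 85 °C
Reagents that add atoms: arylboronate (28), Oc1ccc(B2OC(C)(C)C(C)(C)O2)cc1CC=C
Why: Suzuki–Miyaura coupling; with this bisphosphine catalyst oxidative addition takes place at C–Br and leaves C–Cl, and the tertiary aryl ether and the tertiary silyl ether are stable to aqueous phosphate.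

Step 19
Reactants: 29 biaryl chloride
Product: 30 triethylsilyl ether of the target at the side-chain oxygen
Conditions: CH2=CHCH2SnBu3, Pd2(dba)3 (cat.), P(t-Bu)3 (cat.), CsF, 1,4-dioxane, 100 °C
Reagents that add atoms: allyltributylstannane, C=CC[Sn](CCCC)(CCCC)CCCC
Why: Stille coupling of an aryl chloride with an allylstannane on zerovalent palladium carrying a bulky, electron-rich trialkylphosphine, with fluoride activation of tin; the chloride para to the ether oxygen is unhindered, and the reaction is stopped at full conversion to limit migration of the allyl double bonds.

Step 20
Reactants: 30 silyl ether of the target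
Product: 31 target CNP0342687.1
Conditions: Bu4NF, THF, rt → 45 °C; aq. NH4Cl
Reagents that add atoms: none
Why: Fluoride cleavage of the tertiary triethylsilyl ether under basic conditions, which spare the acid-labile tertiary alkyl aryl ether and the allyl groups.

## Compound list

1 | 7-methoxy-1-tetralone | COc1ccc2CCCC(=O)c2c1 | starting material
2 | dimethyl carbonate | COC(=O)OC | starting material
3 | methyl 7-methoxy-1-oxo-1,2,3,4-tetrahydronaphthalene-2-carboxylate (racemic) | COC(=O)C1CCc2ccc(OC)cc2C1=O | intermediate
4 | methyl 1-hydroxy-7-methoxy-1,2,3,4-tetrahydronaphthalene-2-carboxylate (diastereomer mixture, not isolated) | COC(=O)C1CCc2ccc(OC)cc2C1O | intermediate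
5 | methyl 7-methoxy-3,4-dihydronaphthalene-2-carboxylate | COC(=O)C1=Cc2cc(OC)ccc2CC1 | intermediate
6 | 7-methoxy-3,4-dihydronaphthalene-2-carboxylic acid | OC(=O)C1=Cc2cc(OC)ccc2CC1 | intermediate
7 | (2R)-7-methoxy-1,2,3,4-tetrahydronaphthalene-2-carboxylic acid | COc1ccc2CC[C@@H](C(=O)O)Cc2c1 | intermediate
8 | methyl (2R)-7-methoxy-1,2,3,4-tetrahydronaphthalene-2-carboxylate | COC(=O)[C@@H]1CCc2ccc(OC)cc2C1 | intermediate
9 | 2-[(2R)-7-methoxy-1,2,3,4-tetrahydronaphthalen-2-yl]propan-2-ol | COc1ccc2CC[C@@H](C(C)(C)O)Cc2c1 | intermediate
10 | 2-[(2R)-7-methoxy-1,2,3,4,5,8-hexahydronaphthalen-2-yl]propan-2-ol | CC(C)(O)[C@@H]1CCC2=C(C1)CC(OC)=CC2 | intermediate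
11 | ethylene glycol | OCCO | starting material
12 | C3 ethylene ketal with C4a=C8a alkene and (6R)-2-hydroxypropan-2-yl group | CC(C)(O)[C@@H]1CCC2=C(C1)CC1(CC2)OCCO1 | intermediate
13 | diiodomethane | ICI | starting material
14 | (6R)-3,3-ethylenedioxy-4a,8a-methanodecalin carbinol, methano bridge β and cis to the C6 side chain | CC(C)(O)[C@@H]1CC[C@@]23CCC4(OCCO4)C[C@@]2(C3)C1 | intermediate
15 | 4a,8a-methanodecalin-3-one carbinol (not isolated) | CC(C)(O)[C@@H]1CC[C@@]23CCC(=O)C[C@@]2(C3)C1 | intermediate
16 | (4aS,7R)-7-(2-hydroxypropan-2-yl)-4a-methyl-4,4a,5,6,7,8-hexahydronaphthalen-2(3H)-one | O=C1CC[C@]2(C)CC[C@@H](C(C)(C)O)CC2=C1 | intermediate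
17 | triethylsilyl ether of 16 | O=C1CC[C@]2(C)CC[C@@H](C(C)(C)O[Si](CC)(CC)CC)CC2=C1 | intermediate
18 | trans-fused 8a-methyl-6-[2-(triethylsilyloxy)propan-2-yl]decalin-3-one (C4a–H α) | O=C1CC[C@]2(C)CC[C@@H](C(C)(C)O[Si](CC)(CC)CC)C[C@H]2C1 | intermediate
19 | C3 tertiary alcohol (α-OH axial, β-CH3 equatorial), side chain silylated | O[C@]1(C)CC[C@]2(C)CC[C@@H](C(C)(C)O[Si](CC)(CC)CC)C[C@H]2C1 | intermediate
20 | 2-bromo-4-chloro-1-iodobenzene | Clc1ccc(I)c(Br)c1 | starting material
21 | 1,3,5-trimethoxybenzene | COc1cc(OC)cc(OC)c1 | starting material
22 | 2-bromo-4-chloro-1-[hydroxy(tosyloxy)iodo]benzene (not isolated) | Cc1ccc(S(=O)(=O)OI(O)c2ccc(Cl)cc2Br)cc1 | intermediate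
23 | (2-bromo-4-chlorophenyl)(2,4,6-trimethoxyphenyl)iodonium 4-methylbenzenesulfonate | COc1cc(OC)c([I+]c2ccc(Cl)cc2Br)c(OC)c1.Cc1ccc(S(=O)(=O)[O-])cc1 | intermediate
24 | 2-bromo-4-chlorophenyl ether of 19 | Clc1ccc(O[C@]2(C)CC[C@]3(C)CC[C@@H](C(C)(C)O[Si](CC)(CC)CC)C[C@H]3C2)c(Br)c1 | intermediate
25 | allyl 4-bromophenyl ether | C=CCOc1ccc(Br)cc1 | starting material
26 | 6-allyl-4-bromocyclohexa-2,4-dien-1-one (not isolated) | O=C1C=CC(Br)=CC1CC=C | intermediate
27 | 2-allyl-4-bromophenol | Oc1ccc(Br)cc1CC=C | intermediate
28 | 2-allyl-4-(4,4,5,5-tetramethyl-1,3,2-dioxaborolan-2-yl)phenol | Oc1ccc(B2OC(C)(C)C(C)(C)O2)cc1CC=C | intermediate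
29 | biaryl chloride: 4-chloro-2-(3-allyl-4-hydroxyphenyl)phenyl ether of 19 | Clc1ccc(O[C@]2(C)CC[C@]3(C)CC[C@@H](C(C)(C)O[Si](CC)(CC)CC)C[C@H]3C2)c(-c2ccc(O)c(CC=C)c2)c1 | intermediate
30 | side-chain triethylsilyl ether of the target | C=CCc1ccc(O[C@]2(C)CC[C@]3(C)CC[C@@H](C(C)(C)O[Si](CC)(CC)CC)C[C@H]3C2)c(-c2ccc(O)c(CC=C)c2)c1 | intermediate
31 | CNP0342687.1 | C=CCc1ccc(O[C@]2(C)CC[C@]3(C)CC[C@@H](C(C)(C)O)C[C@H]3C2)c(-c2ccc(O)c(CC=C)c2)c1 | target

## Step count and least certain steps

Total: 20 steps. Longest linear sequence: 17 steps (steps 1–13, 15, 18, 19, 20). Step 14 makes the arylating agent and steps 16–17 make the boronate.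

**Step 9 (key step).** The directing oxygen is three carbons away from the alkene and sits on an equatorial substituent, so carbenoid delivery from it may be slow. Unassisted or ketal-assisted addition to the α face can then compete, which would erode facial selectivity at C4a/C8a; the tetrasubstituted alkene may also convert slowly. Fallback: the director is changed to a primary hydroxyl, whose small CH2O–Zn arm can take the axial orientation directly over the β face (the cis-directing behaviour of cyclohex-3-enylmethanols). The fallback sets out from ester 8 and comes back at 14. LiAlH4 in THF gives [(2R)-7-methoxy-1,2,3,4-tetrahydronaphthalen-2-yl]methanol F1. Li/NH3/t-BuOH gives the hexahydro enol ether carbinol F2. Ethylene glycol 11 with catalytic TsOH gives the hydroxymethyl ketal F3. Et2Zn/CH2I2 in CH2Cl2 gives the β-methano hydroxymethyl ketal F4. TEMPO (cat.)/NaOCl (cat.)/NaClO2 in buffered MeCN gives the carboxylic acid F5. MeI/K2CO3 in DMF gives the methyl ester F6, and CH3MgBr converts it into 14.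

**Step 15.** The alkoxide is hindered and strongly basic. Ligand exchange at iodine may be slow, and base-induced aryne formation from the iodonium salt or transfer of the trimethoxyphenyl group would cost yield and regiochemical integrity. Fallback: nucleophilic aromatic substitution in place of ligand coupling at iodine. It sets out from 19 and comes back at 24: the potassium alkoxide (KH, 18-crown-6, THF, no amide base present) is heated with 2-bromo-4-chloro-1-fluorobenzene (Fc1ccc(Cl)cc1Br), in which fluoride is displaced from the carbon activated by the ortho bromine and para chlorine. No new intermediate arises.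

**Step 10.** The acid needed for the cyclopropane opening may ionise the tertiary carbinol faster than water returns it, leading to dehydration or to loss of configuration at C6 through an exocyclic alkene. Fallback: the two events are separated and the ring is opened without acid. It sets out from 14 and comes back at 16: pyridinium p-toluenesulfonate in wet acetone at rt hydrolyses only the ketal and gives cyclopropyl ketone 15, now isolated; KOH in MeOH at reflux then effects the base-induced fission of the homoconjugated cyclopropyl ketone (the counterpart of the acid cleavage) to enone 16. No new intermediate arises.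

**Step 19.** Oxidative addition into an electron-rich aryl chloride may be sluggish, and at 100 °C palladium hydride species may move the allyl double bonds into conjugation. Partial loss of the silyl group to fluoride is harmless, because it leads to the target. Fallback: the halogens are exchanged so that the allyl group enters at a bromide and the biaryl bond is made at the chloride. It sets out from 19 and comes back at 30. The isomeric salt (4-bromo-2-chlorophenyl)(2,4,6-trimethoxyphenyl)iodonium 4-methylbenzenesulfonate F7 is made as in step 14 from 4-bromo-2-chloro-1-iodobenzene and 21. It arylates the sodium alkoxide of 19 to the 4-bromo-2-chlorophenyl ether F8. Pd(PPh3)4 with allyltributylstannane in PhMe gives the 4-allyl-2-chlorophenyl ether F9. Pd(OAc)2/SPhos/K3PO4 in PhMe/H2O then couples F9 with boronate 28 to give 30.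

**Step 13.** Addition of the titanium reagent to the ketone may be slow, and equatorial attack may not be exclusive, giving some of the C3 epimer. Fallback: the C3 configuration is set by a sulfoxonium ylide and hydride instead of a methyl nucleophile. It sets out from 18 and comes back at 19: Me3S(O)I/NaH in DMSO adds the methylene group equatorially and gives the spiro-epoxide F10 with axial α-oxygen; LiEt3BH in THF opens it at the CH2 terminus to 19.

**Step 4.** The enantioselectivity may be incomplete, or the sense opposite to the one assumed. Fallback: resolution in place of asymmetric catalysis. It sets out from 6 and comes back at 7: H2 over palladium on carbon in EtOAc gives racemic 7-methoxy-1,2,3,4-tetrahydronaphthalene-2-carboxylic acid F11. Crystallisation with 1-phenylethylamine of the appropriate handedness gives the diastereomerically pure ammonium salt F12 of the (R)-acid. Aqueous HCl liberates 7.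

## Further compounds

F1 | step 9 | [(2R)-7-methoxy-1,2,3,4-tetrahydronaphthalen-2-yl]methanol | COc1ccc2CC[C@@H](CO)Cc2c1
F2 | step 9 | [(2R)-7-methoxy-1,2,3,4,5,8-hexahydronaphthalen-2-yl]methanol | OC[C@@H]1CCC2=C(C1)CC(OC)=CC2
F3 | step 9 | C3 ethylene ketal with C4a=C8a alkene and (6R)-hydroxymethyl group | OC[C@@H]1CCC2=C(C1)CC1(CC2)OCCO1
F4 | step 9 | (6R)-3,3-ethylenedioxy-6-(hydroxymethyl)-4a,8a-methanodecalin, methano bridge β | OC[C@@H]1CC[C@@]23CCC4(OCCO4)C[C@@]2(C3)C1
F5 | step 9 | (6R)-3,3-ethylenedioxy-4a,8a-methanodecalin-6-carboxylic acid, methano bridge β | OC(=O)[C@@H]1CC[C@@]23CCC4(OCCO4)C[C@@]2(C3)C1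
F6 | step 9 | methyl (6R)-3,3-ethylenedioxy-4a,8a-methanodecalin-6-carboxylate, methano bridge β | COC(=O)[C@@H]1CC[C@@]23CCC4(OCCO4)C[C@@]2(C3)C1
F0 | step 15 | none | none
F0 | step 10 | none | none
F7 | step 19 | (4-bromo-2-chlorophenyl)(2,4,6-trimethoxyphenyl)iodonium 4-methylbenzenesulfonate | COc1cc(OC)c([I+]c2ccc(Br)cc2Cl)c(OC)c1.Cc1ccc(S(=O)(=O)[O-])cc1
F8 | step 19 | 4-bromo-2-chlorophenyl ether of 19 | Brc1ccc(O[C@]2(C)CC[C@]3(C)CC[C@@H](C(C)(C)O[Si](CC)(CC)CC)C[C@H]3C2)c(Cl)c1
F9 | step 19 | 4-allyl-2-chlorophenyl ether of 19 | C=CCc1ccc(O[C@]2(C)CC[C@]3(C)CC[C@@H](C(C)(C)O[Si](CC)(CC)CC)C[C@H]3C2)c(Cl)c1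
F10 | step 13 | C3 spiro-epoxide of 18 (oxygen axial α, CH2 equatorial β) | O1C[C@]12CC[C@]3(C)CC[C@@H](C(C)(C)O[Si](CC)(CC)CC)C[C@H]3C2
F11 | step 4 | racemic 7-methoxy-1,2,3,4-tetrahydronaphthalene-2-carboxylic acid | COc1ccc2CCC(C(=O)O)Cc2c1
F12 | step 4 | 1-phenylethylammonium (2R)-7-methoxy-1,2,3,4-tetrahydronaphthalene-2-carboxylate (one diastereomer, amine stereochemistry not shown) | COc1ccc2CC[C@@H](C(=O)[O-])Cc2c1.CC([NH3+])c1ccccc1
A1 | alternative 1 | 2-bromo-4-chlorophenyl 3-[1-methyl-2-methylidene-4-(2-triethylsilyloxypropan-2-yl)cyclohexyl]propanoate | O=C(Oc1ccc(Cl)cc1Br)CC[C@]1(C)CC[C@@H](C(C)(C)O[Si](CC)(CC)CC)CC1=C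
A2 | alternative 1 | aryl enol ether from methylenation of A1 | C=C(Oc1ccc(Cl)cc1Br)CC[C@]1(C)CC[C@@H](C(C)(C)O[Si](CC)(CC)CC)CC1=C
A3 | alternative 1 | octalin tertiary aryl ether with C4a=C5 alkene | Clc1ccc(O[C@]2(C)CC[C@]3(C)CC[C@@H](C(C)(C)O[Si](CC)(CC)CC)C=C3C2)c(Br)c1
A4 | alternative 2 | (5R)-dihydrocarvone (C2 epimers) | CC1CC[C@@H](C(C)=C)CC1=O
A5 | alternative 2 | imine of A4 with (R)-1-phenylethylamine | CC1CC[C@@H](C(C)=C)CC1=N[C@H](C)c1ccccc1
A6 | alternative 2 | but-3-en-2-one | CC(=O)C=C
A7 | alternative 2 | 8a-methyl octalenone with the C6 isopropenyl group | O=C1CC[C@]2(C)CC[C@@H](C(C)=C)CC2=C1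
A8 | alternative 3 | tert-butyldimethylsilyl dienol ether with exocyclic methylene and 4-methylpent-3-enyl chain at C8a | C=C1C=C(O[Si](C)(C)C(C)(C)C)CC[C@]1(C)CCC=C(C)C
A9 | alternative 3 | 8a-methyl octalenone with the C6 hydroxyisopropyl group (identical with 16) | O=C1CC[C@]2(C)CC[C@@H](C(C)(C)O)CC2=C1
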